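**Remarks on the chemistry (assumptions)**
- The target is taken as the free bis(hydrogen sulfate) as drawn, so the last step ends with proton exchange on an acid resin; for storage a salt form would be preferred.
- Diosmetin 9 is itself an article of commerce, but it is built here, because a total synthesis of the skeleton is asked for.

## Analysis of the target

The target is a flavone. Ring A (C4a, C5, C6, C7, C8, C8a) is fused to the 4-pyranone ring C (O1, C2, C3, C4, C4a, C8a), and ring B (C1' to C6') sits on C2. Ring A has the phloroglucinol pattern: O1 on C8a, a free hydroxyl on C5 and a hydrogen sulfate on O7. Ring B carries a hydrogen sulfate on O3' and a methyl ether on O4'. The molecule has no stereocenter and is achiral, so nothing has to be set or preserved.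

The sensitive groups are the two aryl hydrogen sulfates. They are hydrolysed by acid, are strongly ionic, and do not tolerate silica chromatography, palladium catalysis or hydrogenation conditions well, so they must be introduced last. The 5-OH is hydrogen-bonded to the C4 carbonyl and is the least nucleophilic phenol, so the two sulfates sit exactly on the two non-chelated phenols of diosmetin. The O4' methyl ether forbids methyl ethers as protecting groups elsewhere.

The difficulty is therefore not stereochemistry. It lies in telling five oxygens apart and in building ring C, whose C4 carbonyl is wedged between the doubly ortho-oxygenated C4a and C3. The feature that invites the key move is that C4 is an isolated one-carbon carbonyl unit, bonded only to the aryl carbon C4a and to the C3=C2 unit, with O1 ortho to C4a. Ring C can thus be read as an aryl iodide carbon, carbon monoxide, an alkyne and an ortho phenol oxygen.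

## Retrosynthetic reasoning

**10 to 9 (sulfates last).** The two S–O bonds at O7 and O3' are cut first. The sulfate esters would not survive the palladium step, the hydrogenolysis or chromatography, and the chelation of the 5-OH offers the required site selectivity without a protecting group. The forward reaction has to sulfonate the two free, non-chelated phenols of diosmetin 9 and leave the hydrogen-bonded 5-OH untouched.

**9 to 8 (one global deprotection).** The O–CH2 bonds of three benzyl ethers at O5, O7 and O3' are cut. Benzyl is used because the O4' methyl ether must survive, which rules out methyl, and because all three groups fall in one hydrogenolysis. The forward reaction must not reduce C2=C3 of ring C.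

**8 to 2 + 4 + 5 (key disconnection).** Three bonds of ring C are cut in one operation: C4a–C4, C4–C3 and O1–C2. C4 becomes carbon monoxide 5. C2 and C3 become the alkyne carbons of 4. Ring A becomes iodophenol 2, whose iodine marks C4a and whose free hydroxyl becomes O1. Any cut that keeps the C4a–C4 bond demands a C-acylated, selectively protected phloroglucinol and builds ring C bond by bond; here each of the three components is at most one step from a commercial compound. The forward reaction has to take up CO before the acetylide is coupled (giving ynone 6) and then close the six-membered ring through the amine adduct 7.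

**2 to 1 (ring A partner).** The C–I bond is cut. The forward reaction is an iodination of 1 that must go ortho to the free hydroxyl (C2/C6, equivalent) and not para to it (C4).

**4 to 3 (ring B partner).** The terminal alkyne carbon is removed, which leads back to aldehyde 3. The forward reaction is a one-carbon homologation of a non-enolisable aryl aldehyde.

## Alternatives that were turned down

**Alternative 1:** the textbook Baker–Venkataraman route, cutting C2–C3 and O1–C2.
- Forward key step: the ester 2-acetyl-3,5-bis(benzyloxy)phenyl 3-(benzyloxy)-4-methoxybenzoate A1 rearranges under base (intramolecular Claisen-type acyl transfer) to the 1,3-diketone A2, and acid cyclodehydration of A2 gives 8.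
- Why turned down: A1 already needs the C4a–C4 bond in a selectively protected ring A aryl methyl ketone. Ring C then costs three operations (O-acylation, rearrangement, cyclodehydration), each forming one bond. The hot acid of the last operation endangers the benzyl ethers, above all the one at O5 next to the carbonyl. The sequence is linear and about two steps longer than the chosen route, and it is the route most chemists would draw first.

**Alternative 2:** cutting C2–C1', so that ring B is attached to a finished chromone.
- Forward key step: oxidative C–H arylation (oxidative Heck type) of 5,7-bis(benzyloxy)-4H-chromen-4-one A3 at C2 with [3-(benzyloxy)-4-methoxyphenyl]boronic acid A4 under divalent palladium, giving 8.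
- Why turned down: the key step forms one bond and no ring. Ring C must already exist in A3, which itself needs about three steps from a ring A ketone, so the precursor is hardly simpler than the product. Arylation at C3, the nucleophilic enone carbon, competes and would give the isoflavone skeleton. The O5 ether next to the carbonyl can chelate the metal and slow the turnover.

**Alternative 3:** a two-component [3+3] cut of C4a–C4 and O1–C2 (Mentzer pyrone annulation).
- Forward key step: benzene-1,3,5-triol A5 and ethyl 3-(3-hydroxy-4-methoxyphenyl)-3-oxopropanoate A6 are fused at about 240 °C without solvent. The aroylketene A7 formed by loss of ethanol acylates A5 at carbon, and cyclodehydration gives 9 directly, without protecting groups.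
- Why turned down: it is about two steps shorter on paper, but its selectivity rests on nothing in the substrate. The same two reactants are the Pechmann pair: attack of A5 on the ketone carbonyl followed by lactonisation gives the isomeric 4-arylcoumarin A8, and the partition between the two pathways cannot be steered by a catalyst, ligand or protecting group. A7 carries a free phenol of its own and A5 three more, so O-acylation and oligoester formation compete in the melt. The product 9 and the isomer A8 are polyphenols of the same formula and similar polarity, which are hard to separate. The saving in steps was judged not to outweigh a C–C bond formation that offers no handle for correction.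

Key step: step 3

## Steps

Step 1
Reactants: 1 3,5-bis(benzyloxy)phenol
Product: 2 3,5-bis(benzyloxy)-2-iodophenol
Conditions: NIS (1.0 equiv), CH2Cl2, −40 → 0 °C, dark
Reagents that add atoms: N-iodosuccinimide, O=C1CCC(=O)N1I
Why: Electrophilic aromatic iodination of a triply activated ring; the two equivalent positions ortho to the hydroxyl are flanked by OH and one benzyloxy group, whereas C4 lies between two benzyloxy groups, so the large iodine electrophile, delivered through a hydrogen bond from the phenol to NIS, should enter at C2. One equivalent at low temperature limits di-iodination.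

Step 2
Reactants: 3 3-(benzyloxy)-4-methoxybenzaldehyde
Product: 4 2-(benzyloxy)-4-ethynyl-1-methoxybenzene
Conditions: dimethyl (1-diazo-2-oxopropyl)phosphonate (1.3 equiv), K2CO3 (2 equiv), MeOH/THF, 0 °C → rt
Reagents that add atoms: dimethyl (1-diazo-2-oxopropyl)phosphonate (Bestmann–Ohira reagent), COP(=O)(OC)C(=[N+]=[N-])C(C)=O
Why: Seyferth–Gilbert homologation in the Bestmann–Ohira variant; methanolysis of the reagent gives the diazomethylphosphonate anion, which adds to the non-enolisable aldehyde, and loss of dimethyl phosphate and dinitrogen with a 1,2-shift gives the terminal alkyne. Both ethers are inert to K2CO3 in methanol.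

Step 3
Reactants: 2 3,5-bis(benzyloxy)-2-iodophenol; 4 2-(benzyloxy)-4-ethynyl-1-methoxybenzene (1.3 equiv); 5 carbon monoxide
Product: 8 5,7-bis(benzyloxy)-2-[3-(benzyloxy)-4-methoxyphenyl]-4H-chromen-4-one, via 2-hydroxyaryl ynone 6 (not isolated), via diethylamino enone 7 (not isolated)
Conditions: PdCl2(dppf) (5 mol %), CO (5 bar), Et2NH/DMF 1:3, 90 °C, no copper salt
Reagents that add atoms: none
Why: This is a palladium-catalysed carbonylative Sonogashira annulation of a 2-iodophenol with a terminal arylacetylene, the closest known reaction type, which gives flavones from simple 2-iodophenols in secondary amine media. Zerovalent palladium, formed from PdCl2(dppf) in the amine/CO medium, inserts into the C–I bond of 2, CO 5 migrates in to give an aroylpalladium species, and amine-assisted transfer of the acetylide of 4 followed by reductive elimination gives ynone 6, which forms C4a–C4 and C4–C3. Diethylamine then adds to C2 of 6 to give the vinylogous amide 7, and the ortho hydroxyl displaces the amine at the same carbon by addition–elimination, a 6-endo-trig closure (net 6-endo-dig on the ynone) that forms O1–C2 and ring C. The step needs three selectivities: CO uptake before acetylide transfer, six- over five-membered closure, and capture of the aroylpalladium by the acetylide and not by the amine. The first should be secured by the CO pressure and by the crowded, electron-rich, di-ortho-oxygenated arylpalladium, which inserts CO faster than it accepts the acetylide; the second by the secondary amine, because closure through 7 fixes the ring size before 5-exo attack of the phenoxide on the free ynone can compete; the third by the hindered aroyl group, which slows aminolysis, and by the excess of 4. Only one oxygen nucleophile is free in 6 (O5, O7 and O3' are benzylated), so a single flavone can form, and no stereocenter is created.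

Step 4
Reactants: 8 5,7-bis(benzyloxy)-2-[3-(benzyloxy)-4-methoxyphenyl]-4H-chromen-4-one
Product: 9 5,7-dihydroxy-2-(3-hydroxy-4-methoxyphenyl)-4H-chromen-4-one (diosmetin)
Conditions: H2 (1 atm), 10% Pd/C, THF/MeOH 1:1, rt, stopped after uptake of three equivalents
Reagents that add atoms: none
Why: Hydrogenolysis of three aryl benzyl ethers over palladium; the benzylic C–O bonds should be cleaved much faster than the vinylogous ester C2=C3 of the flavone is reduced, and the methyl ether is inert.

Step 5
Reactants: 9 5,7-dihydroxy-2-(3-hydroxy-4-methoxyphenyl)-4H-chromen-4-one (diosmetin)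
Product: 10 luteolin 4'-methyl ether 7,3'-disulfate (5-hydroxy-2-[4-methoxy-3-(sulfooxy)phenyl]-4-oxo-4H-chromen-7-yl hydrogen sulfate)
Conditions: SO3·pyridine (3 equiv), pyridine/DMF, 0 °C → rt; then sulfonic acid resin (H+ form), H2O/MeOH, 0 °C, freeze-drying
Reagents that add atoms: sulfur trioxide–pyridine complex, O=S(=O)([O-])[n+]1ccccc1
Why: O-Sulfonation of phenols with a sulfur trioxide–amine complex; the 7-OH and 3'-OH are the only non-chelated phenols, whereas the 5-OH is held in a hydrogen bond to the C4 carbonyl and should react far more slowly, so a controlled excess should stop at the 7,3'-disulfate. Proton exchange on the resin in the cold converts the pyridinium form of 10 into the acid form drawn.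

## Compound list

1 | 3,5-bis(benzyloxy)phenol | Oc1cc(OCc2ccccc2)cc(OCc2ccccc2)c1 | starting material
2 | 3,5-bis(benzyloxy)-2-iodophenol | Oc1cc(OCc2ccccc2)cc(OCc2ccccc2)c1I | intermediate
3 | 3-(benzyloxy)-4-methoxybenzaldehyde | O=Cc1ccc(OC)c(OCc2ccccc2)c1 | starting material
4 | 2-(benzyloxy)-4-ethynyl-1-methoxybenzene | C#Cc1ccc(OC)c(OCc2ccccc2)c1 | intermediate
5 | carbon monoxide | [C-]#[O+] | starting material
6 | 1-[2,4-bis(benzyloxy)-6-hydroxyphenyl]-3-[3-(benzyloxy)-4-methoxyphenyl]prop-2-yn-1-one (not isolated) | O=C(C#Cc1ccc(OC)c(OCc2ccccc2)c1)c1c(O)cc(OCc2ccccc2)cc1OCc1ccccc1 | intermediate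
7 | (E)-1-[2,4-bis(benzyloxy)-6-hydroxyphenyl]-3-[3-(benzyloxy)-4-methoxyphenyl]-3-(diethylamino)prop-2-en-1-one (not isolated; E isomer drawn, the geometry is not controlled and has no consequence) | CCN(CC)/C(=C/C(=O)c1c(O)cc(OCc2ccccc2)cc1OCc1ccccc1)c1ccc(OC)c(OCc2ccccc2)c1 | intermediate
8 | 5,7-bis(benzyloxy)-2-[3-(benzyloxy)-4-methoxyphenyl]-4H-chromen-4-one | COc1ccc(-c2cc(=O)c3c(OCc4ccccc4)cc(OCc4ccccc4)cc3o2)cc1OCc1ccccc1 | intermediate
9 | 5,7-dihydroxy-2-(3-hydroxy-4-methoxyphenyl)-4H-chromen-4-one (diosmetin) | COc1ccc(-c2cc(=O)c3c(O)cc(O)cc3o2)cc1O | intermediate
10 | luteolin 4'-methyl ether 7,3'-disulfate | COc1ccc(-c2cc(=O)c3c(O)cc(OS(=O)(=O)O)cc3o2)cc1OS(=O)(=O)O | target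

## Step count and risk

Total step count: 5. Longest linear sequence: 4 steps (1 → 2 → 8 → 9 → 10, or equally 3 → 4 → 8 → 9 → 10).

**Step 3 (key step).** Three things are most likely to go wrong: acetylide transfer before CO uptake (a plain Sonogashira coupling followed by five-membered closure), closure of the ynone in the 5-exo mode, and aminolysis of the aroylpalladium by diethylamine. All three arise because three rates must be ordered at one crowded, electron-rich arylpalladium centre.
Fallback: it sets out from 3 and comes back to the route at 8. Commercial 2',4',6'-trihydroxyacetophenone is benzylated twice (BnBr, K2CO3, DMF; the chelated hydroxyl stays free) to give 1-[2,4-bis(benzyloxy)-6-hydroxyphenyl]ethan-1-one F1. Claisen–Schmidt condensation of F1 with 3 (KOH, EtOH) should give the chalcone (E)-1-[2,4-bis(benzyloxy)-6-hydroxyphenyl]-3-[3-(benzyloxy)-4-methoxyphenyl]prop-2-en-1-one F2. Oxidative cyclisation of F2 with catalytic iodine in DMSO at about 130 °C should give 8.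

**Step 1.** Iodination at the position para to the hydroxyl, or a second iodination, may compete, because all three ring positions are activated by three oxygens and the preference for C2 rests on sterics and hydrogen-bond delivery only.
Fallback: it sets out from 1 and comes back at 2, with the regiochemistry fixed by a directing group. Carbamoylation of 1 (Et2NCOCl, K2CO3, MeCN, reflux) gives 3,5-bis(benzyloxy)phenyl diethylcarbamate F3. Directed ortho-metalation (s-BuLi, TMEDA, THF, −78 °C) at the position between the carbamate and a benzyloxy group, with an iodine quench at −78 °C, gives 3,5-bis(benzyloxy)-2-iodophenyl diethylcarbamate F4. Hydrolysis (KOH, EtOH/H2O, reflux) returns 2.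

**Step 5.** Sulfation may be incomplete at the 3'-OH, which is flanked by the methoxy group, or may creep onto the chelated 5-OH when forced. The sulfate esters may also hydrolyse during isolation of the acid form, and the ionic product mixture cannot be purified on silica.
Fallback: it sets out from 9 and comes back at 10, carrying the sulfates as neutral, chromatographable diesters. Diosmetin 9 is treated with 2,2,2-trichloroethyl chlorosulfate (Et3N, DMAP, THF, 0 °C) to give 5-hydroxy-2-{4-methoxy-3-[(2,2,2-trichloroethoxy)sulfonyloxy]phenyl}-4-oxo-4H-chromen-7-yl 2,2,2-trichloroethyl sulfate F5, which is purified on silica. Reductive removal of both trichloroethyl groups (zinc dust, HCO2NH4, MeOH, rt) and proton exchange give 10.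

**Step 4.** Over-reduction of the C2=C3 bond of ring C, or stalling when the poorly soluble product coats the catalyst, are the likely failures.
Fallback: it sets out from 8 and comes back at 9 without any new compound (F0). The reductive cleavage is replaced by Lewis-acid cleavage with cation capture (BCl3, pentamethylbenzene, CH2Cl2, −78 °C), which cannot touch the C2=C3 bond and should leave the methyl ether at low temperature.

## Further compounds

F1 | step 3 | 1-[2,4-bis(benzyloxy)-6-hydroxyphenyl]ethan-1-one | CC(=O)c1c(O)cc(OCc2ccccc2)cc1OCc1ccccc1
F2 | step 3 | (E)-1-[2,4-bis(benzyloxy)-6-hydroxyphenyl]-3-[3-(benzyloxy)-4-methoxyphenyl]prop-2-en-1-one | O=C(/C=C/c1ccc(OC)c(OCc2ccccc2)c1)c1c(O)cc(OCc2ccccc2)cc1OCc1ccccc1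
F3 | step 1 | 3,5-bis(benzyloxy)phenyl diethylcarbamate | CCN(CC)C(=O)Oc1cc(OCc2ccccc2)cc(OCc2ccccc2)c1
F4 | step 1 | 3,5-bis(benzyloxy)-2-iodophenyl diethylcarbamate | CCN(CC)C(=O)Oc1cc(OCc2ccccc2)cc(OCc2ccccc2)c1I
F5 | step 5 | 5-hydroxy-2-{4-methoxy-3-[(2,2,2-trichloroethoxy)sulfonyloxy]phenyl}-4-oxo-4H-chromen-7-yl 2,2,2-trichloroethyl sulfate | COc1ccc(-c2cc(=O)c3c(O)cc(OS(=O)(=O)OCC(Cl)(Cl)Cl)cc3o2)cc1OS(=O)(=O)OCC(Cl)(Cl)Cl
F0 | step 4 | none | none
A1 | alternative 1 | 2-acetyl-3,5-bis(benzyloxy)phenyl 3-(benzyloxy)-4-methoxybenzoate | CC(=O)c1c(OC(=O)c2ccc(OC)c(OCc3ccccc3)c2)cc(OCc2ccccc2)cc1OCc1ccccc1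
A2 | alternative 1 | 1-[2,4-bis(benzyloxy)-6-hydroxyphenyl]-3-[3-(benzyloxy)-4-methoxyphenyl]propane-1,3-dione | O=C(CC(=O)c1ccc(OC)c(OCc2ccccc2)c1)c1c(O)cc(OCc2ccccc2)cc1OCc1ccccc1
A3 | alternative 2 | 5,7-bis(benzyloxy)-4H-chromen-4-one | O=c1ccoc2cc(OCc3ccccc3)cc(OCc3ccccc3)c12
A4 | alternative 2 | [3-(benzyloxy)-4-methoxyphenyl]boronic acid | COc1ccc(B(O)O)cc1OCc1ccccc1
A5 | alternative 3 | benzene-1,3,5-triol | Oc1cc(O)cc(O)c1
A6 | alternative 3 | ethyl 3-(3-hydroxy-4-methoxyphenyl)-3-oxopropanoate | CCOC(=O)CC(=O)c1ccc(OC)c(O)c1
A7 | alternative 3 | 3-(3-hydroxy-4-methoxyphenyl)-3-oxoprop-1-en-1-one | COc1ccc(C(=O)C=C=O)cc1O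
A8 | alternative 3 | 5,7-dihydroxy-4-(3-hydroxy-4-methoxyphenyl)-2H-chromen-2-one | COc1ccc(-c2cc(=O)oc3cc(O)cc(O)c23)cc1O
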